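The numbers in the tables are simulated on assumed constants; noise was put on by code.

The vessel is closed and stirred and stays at one temperature, and electrophile and nucleophile go in at 0.38 M and 0.399 M.

| flask | electrophile | nucleophile | free base | remark | time |
|---|---|---|---|---|---|
| amber | 0.38 M | 0.399 M | 0.76 M | run made earlier |  |
| violet | 0.38 M | 0.399 M | 2.3 M | run made earlier |  |
| theta | 0.38 M | 0.399 M | 1.10 M |  | 10 h |
| alpha | 0.38 M | 0.399 M | 1.70 M |  | 10 h |
| beta | 0.38 M | 0.399 M | 2.60 M |  | 10 h |

| run | time / h | electrophile / % | target / % |
|---|---|---|---|
| amber | 0.500 | 91.2 | 8.1 |
| amber | 0.833 | 86.4 | 14.2 |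
| amber | 1.33 | 79.4 | 19.4 |
| amber | 2.00 | 75.0 | 25.3 |
| amber | 3.00 | 65.7 | 31.7 |
| amber | 5.00 | 54.9 | 38.0 |
| amber | 8.00 | 44.3 | 44.8 |
| violet | 1.00 | 83.3 | 14.2 |
| violet | 2.00 | 72.1 | 22.0 |
| violet | 3.00 | 64.7 | 27.7 |
| violet | 4.00 | 60.7 | 29.2 |
| violet | 5.00 | 56.1 | 31.4 |
| violet | 6.00 | 50.5 | 31.9 |
| violet | 8.00 | 43.3 | 30.1 |

(each reading ± 1 percentage point)



- part of the electrophile that has reacted at the end, theta
- part of the electrophile that has reacted at the end, alpha
- part of the electrophile that has reacted at the end, beta
- what raising the concentration of free base from its lowest to its highest value here does to the part of the electrophile that has reacted (changes below 5 percentage points count as none) (it rises / no change / it falls)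

The decision before me is whether any base level among theta, alpha and beta is worth choosing for the sake of electrophile consumed. The electrophile is the limiting reagent, and the nucleophile charge is 1.05 times its charge, so I freeze the two as equal. The rate then goes as the square of the electrophile, and one over its concentration rises steadily with time.

By the last readings, at 8.00 h, amber shows a rise of 0.414 /M/h and violet 0.431 /M/h. Violet has 3.03 times amber's base, yet the electrophile left differs by 1 percentage point, with a scatter of 1 point. I carry the mean, 0.422 /M/h, as the reciprocal climb, the steady hourly rise of one over the electrophile concentration.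

Run on to 10 h, it gives me 61.6 % reacted at each base level, though beta lies a little above violet. So I leave nucleophile and time as they are and choose the base for the target, which at 8.00 h reads 44.8 % in amber and 30.1 % in violet.

The forecast reads 61 %, 61 % and 61.5 %, with no change as the trend, and my figure is slightly higher than its first value. Its ground: “Its consumption therefore looks zero order in free base over this range”.

The flasks give 61.6 %, 61.7 % and 61.9 %, and the trend is no change, with a change of 0.25 points from lowest to highest base.

    free base + target → over-reaction product (k = 0.0558 /M/h)
    acid set free + free base ⇌ salt of the base (K = 1.10 /M, k = 6.64 /M/h)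
    acid set free → by-product carried off (k = 3.19 /h)
    nucleophile + acid set free ⇌ protonated nucleophile, settled at all times (K = 58.0 /M)
    electrophile + nucleophile → acid set free + target (k = 0.516 /M/h)

The forecast stands, but alpha's figure moves by 5 points with the nucleophile at 0.352 M or 0.452 M, the time and other charges held, or with the reading at 8.18 h or 12.2 h, the charges held. The neighbouring flask is alpha read at 2.5 h. There the reciprocal climb gives 28.6 % reacted, and the flask stands at 30.5 %.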